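Twenty hours was the time I had to judge, so I began by asking which clock in Saturday's closed flask was still running at the end.

| flask | substrate | reagent | time | remark |
|---|---|---|---|---|
| Wednesday's | 19 mM (fed, over 20.0 h) | 19.0 mM | 20 h | a stirred flask in which substrate is dosed at a steady rate over 20.0 h without added volume, worked up at 20 h |
| Saturday's | 19 mM | 19.0 mM | 20 h | a closed flask charged with all of it at once and left for 20 h |
| Tuesday's | 19 mM | 19.0 mM |  | a single well-mixed tank run continuously and read at steady state, 200 h in it on average |
| Friday's | 19 mM | 19.0 mM |  | one stirred flow tank at steady state, fed with the mixture as stated, mean residence time 20 h |

    substrate + reagent → mono adduct (k1 = 0.82 M⁻¹ min⁻¹)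
    reagent + mono adduct → bis adduct (k2 = 1.2 M⁻¹ min⁻¹)
    reagent + bis adduct → tris adduct (k3 = 1.0 M⁻¹ min⁻¹)
    substrate + mono adduct → side product (k4 = 0.13 M⁻¹ min⁻¹)

- in percentages every species weighs as the substrate in it: one side product counts as two
- the stated concentrations are those of everything mixed, before any reaction; amounts are the same in each set-up
- the feed brings no volume worth counting
- run time (Wednesday's): 20 h

- the set-up with the highest share of bis adduct in all that became bis adduct or tris adduct or side product, at the outlet or at the end ("none" if the first two lie within 2 percentage points) (Wednesday's / Saturday's / Tuesday's / Friday's / none)
- share of bis adduct in all that became bis adduct or tris adduct or side product, at the outlet or at the end, Wednesday's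
- share of bis adduct in all that became bis adduct or tris adduct or side product, at the outlet or at the end, Saturday's
- share of bis adduct in all that became bis adduct or tris adduct or side product, at the outlet or at the end, Tuesday's
- share of bis adduct in all that became bis adduct or tris adduct or side product, at the outlet or at the end, Friday's

I counted in half-lives and in fractions of the charge. My measure was the side half-life, the half-life of mono adduct by step 4 with substrate at the full charge, 4.68 h, to be divided by the fraction of substrate standing at that moment (a pseudo-first-order half-life).

In Saturday's flask the substrate's half-life by step 1, with reagent as charged, was 0.741 h, shorter than the side half-life, so I left step 4 out of the first hours. Walking the ladder by hand with the ratios of k1, k2 and k3, I came to substrate 0.400, mono adduct 0.300, bis adduct 0.200 and tris adduct 0.100. The reagent held in these forms came to 1.00 of its charge, so I took it as spent, with step 4 left to use the remaining time.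

I then reckoned the mono adduct at 20 h in two ways. Holding substrate at 0.400 gave a side half-life of 11.7 h and left 0.0917. The second way used the pairing: step 4 takes one substrate with each mono adduct, so their difference stays fixed while their ratio grows exponentially, and this left 0.126. The first way cheated, because in the second reckoning substrate fell to 0.226, less than the 0.400 I had held, and the side half-life lengthened as it fell. I kept the second, which gave a share of 30.9% for Saturday's.

The forecast named Saturday's, with 24%, 31%, 6.3% and 18% in the order asked, saying “The reagent runs out early in the batch”.

The simulation gave Saturday's as best, with 19.4%, 29.0%, 6.33% and 18.1% in the same order. Saturday's flask had not come to rest at 20 h: it held mono adduct 12.7% and substrate 0.221, so the side half-life then stood at 21.2 h, and its share was 21.1% after 200 h. In Friday's tank, with mono adduct 12.3%, bis adduct 9.34% and tris adduct 16.1% at the outlet, I took the side product over the mean stay from the side half-life and closed the balance of the charge on substrate, which came to 0.360 with a side half-life of 13.0 h. Side product then weighed 0.263, and Friday's share came to 18.1%.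

The rate constants are assumed; the result is computed.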